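**Retrosynthetic overview**
1. The last step is a single BCl3 operation that frees both phenols (the peri-chelated 5-OMe and the 3'-OBn) from a fully etherified isoflavone.
2. Key disconnection: the C3–aryl bond is made neither by cross-coupling on a 3-halochromone nor through a deoxybenzoin plus a C1 unit. It comes from a biomimetic iodine(III)-induced 2→3 aryl migration of the isomeric flavanone.
3. The flavanone is made in one flask by Claisen–Schmidt condensation and oxa-Michael closure of a penta-oxygenated acetophenone with a simple benzaldehyde, so ring B needs no boronic or arylacetic acid.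
4. The fifth A-ring oxygen is introduced by bromination and Cu-catalysed methoxylation of a catalogue acetophenone. The aldehyde needs only one benzylation.
5. Ring order: A and B are bought as arenes. Ring C is closed once as a chroman-4-one and becomes the 4-pyranone in the migration step.

Assumption: the target has no stereocentre and no stable stereoaxis, so it is achiral and "single enantiomer" requires no stereocontrol. The only stereocentre on the route (C2 of the flavanone) is made racemic and is erased in step 5. Compounds 1 and 4 are taken as catalogue chemicals.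

**Step 1**
Reactants: 1 1-(6-hydroxy-2,3,4-trimethoxyphenyl)ethan-1-one
Product: 2 1-(3-bromo-2-hydroxy-4,5,6-trimethoxyphenyl)ethan-1-one
Conditions: NBS (1.05 equiv), MeCN, 0 °C to rt, dark
Reagents that add atoms: N-bromosuccinimide, O=C1CCC(=O)N1Br
Why: Electrophilic aromatic bromination (SEAr) can give only one aryl bromide because the ring has a single free position, ortho to the activating OH, and NBS in MeCN without acid or light leaves the acetyl CH3 untouched.

**Step 2**
Reactants: 2 1-(3-bromo-2-hydroxy-4,5,6-trimethoxyphenyl)ethan-1-one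
Product: 3 1-(2-hydroxy-3,4,5,6-tetramethoxyphenyl)ethan-1-one
Conditions: NaOMe (25% in MeOH, 8 equiv), CuBr (20 mol%), DMF, 110 °C; then 1 M HCl
Reagents that add atoms: sodium methoxide, [Na+].[O-]C
Why: This is a copper-catalysed Ullmann-type methoxylation of an o-bromophenolate, the reaction type that converts 5-bromovanillin into syringaldehyde and 5-haloacetovanillone into acetosyringone, and the ketone is held as its unreactive chelated phenoxide while no other C–halogen bond competes.

**Step 3**
Reactants: 4 3-hydroxy-2-methoxybenzaldehyde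
Product: 5 3-(benzyloxy)-2-methoxybenzaldehyde
Conditions: BnBr (1.1 equiv), K2CO3 (1.5 equiv), DMF, 50 °C
Reagents that add atoms: benzyl bromide, BrCc1ccccc1
Why: A Williamson ether synthesis masks the guaiacol-type phenol, which iodine(III) would oxidise in step 5, with a group that BCl3 removes in the same operation as the 5-O-methyl group.

**Step 4**
Reactants: 3 1-(2-hydroxy-3,4,5,6-tetramethoxyphenyl)ethan-1-one; 5 3-(benzyloxy)-2-methoxybenzaldehyde
Product: 7 rac-2-[3-(benzyloxy)-2-methoxyphenyl]-5,6,7,8-tetramethoxy-2,3-dihydro-4H-chromen-4-one, via 2'-hydroxychalcone 6 (not isolated)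
Conditions: KOH (50% aq, 10 equiv), EtOH, rt, 36 h; then AcOH to pH 6, reflux, 24 h
Reagents that add atoms: none
Why: Claisen–Schmidt condensation gives the (E)-chalcone, and in the acetate buffer formed on adding AcOH the 2'-phenol closes by oxa-Michael addition, with the equilibrium favouring the flavanone because the 6'-OMe group twists the chalcone out of conjugation; the new C2 stereocentre is deliberately racemic because step 5 erases it.

**Step 5**
Reactants: 7 rac-2-[3-(benzyloxy)-2-methoxyphenyl]-5,6,7,8-tetramethoxy-2,3-dihydro-4H-chromen-4-one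
Product: 8 3-[3-(benzyloxy)-2-methoxyphenyl]-5,6,7,8-tetramethoxy-4H-chromen-4-one
Conditions: PhI(OH)OTs (1.2 equiv), MeCN, reflux, 6 h
Reagents that add atoms: none
Why: In this hypervalent-iodine oxidative 1,2-aryl shift of a flavanone (Koser's reagent, biomimetic of isoflavone synthase), the acid-generated enol attacks I(III) at C3 anti to the 2-aryl group, the electron-rich o-anisyl ring migrates from C2 to C3 through a phenonium ion as PhI leaves, and loss of H-3 from the O1-stabilised C2 cation gives the chromone and removes the only stereocentre, while every ring oxygen is etherified so no phenol meets the oxidant.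

**Step 6**
Reactants: 8 3-[3-(benzyloxy)-2-methoxyphenyl]-5,6,7,8-tetramethoxy-4H-chromen-4-one
Product: 9 5-hydroxy-3-(3-hydroxy-2-methoxyphenyl)-6,7,8-trimethoxy-4H-chromen-4-one (5,3'-dihydroxy-6,7,8,2'-tetramethoxyisoflavone)
Conditions: BCl3 (1 M in CH2Cl2, 4 equiv), C6HMe5 (3 equiv), CH2Cl2, −78 °C to 0 °C; then 1 M HCl/MeOH, rt
Reagents that add atoms: none
Why: In this Lewis-acid ether cleavage, BCl3 chelated between C4=O and the peri 5-OMe removes that methyl selectively (the reaction type used to make 5-demethyl polymethoxyflavones) and, with pentamethylbenzene trapping the benzyl cation, cleaves the benzyl ether at −78 °C, while the unchelated 6-, 7-, 8- and 2'-OMe groups survive at or below 0 °C.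

**Compound list**
1 | 1-(6-hydroxy-2,3,4-trimethoxyphenyl)ethan-1-one | CC(=O)c1c(O)cc(OC)c(OC)c1OC | starting material
2 | 1-(3-bromo-2-hydroxy-4,5,6-trimethoxyphenyl)ethan-1-one | CC(=O)c1c(O)c(Br)c(OC)c(OC)c1OC | intermediate
3 | 1-(2-hydroxy-3,4,5,6-tetramethoxyphenyl)ethan-1-one | CC(=O)c1c(O)c(OC)c(OC)c(OC)c1OC | intermediate
4 | 3-hydroxy-2-methoxybenzaldehyde | COc1c(O)cccc1C=O | starting material
5 | 3-(benzyloxy)-2-methoxybenzaldehyde | COc1c(OCc2ccccc2)cccc1C=O | intermediate
6 | (E)-3-[3-(benzyloxy)-2-methoxyphenyl]-1-(2-hydroxy-3,4,5,6-tetramethoxyphenyl)prop-2-en-1-one (2'-hydroxychalcone, not isolated) | COc1c(OCc2ccccc2)cccc1/C=C/C(=O)c1c(O)c(OC)c(OC)c(OC)c1OC | intermediate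
7 | rac-2-[3-(benzyloxy)-2-methoxyphenyl]-5,6,7,8-tetramethoxy-2,3-dihydro-4H-chromen-4-one (racemic, C2 left undefined on purpose) | COc1c(OCc2ccccc2)cccc1C1CC(=O)c2c(OC)c(OC)c(OC)c(OC)c2O1 | intermediate
8 | 3-[3-(benzyloxy)-2-methoxyphenyl]-5,6,7,8-tetramethoxy-4H-chromen-4-one | COc1c(OCc2ccccc2)cccc1-c1coc2c(OC)c(OC)c(OC)c(OC)c2c1=O | intermediate
9 | 5-hydroxy-3-(3-hydroxy-2-methoxyphenyl)-6,7,8-trimethoxy-4H-chromen-4-one (achiral) | COc1c(O)cccc1-c1coc2c(OC)c(OC)c(OC)c(O)c2c1=O | target

**Total step count:** 6. **Longest linear sequence:** 5 (steps 1, 2, 4, 5, 6).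

**Three steps most likely to fail, with fallbacks**

**Step 5 (the key aryl shift).**
- Risks: simple dehydrogenation to the isomeric flavone, α-tosyloxylation at C3, ring contraction, participation of the 2-OMe oxygen in place of the arene, and oxidative demethylation of the very electron-rich ring A.
- The fallback replaces the oxidative aryl shift by a redox-neutral 1,2-acyl shift of a chalcone epoxide. It sets out from 6, which is isolated by acidifying step 4 in the cold instead of heating it.
- MOMCl/NaH in DMF at 0 °C gives the MOM ether (E)-3-[3-(benzyloxy)-2-methoxyphenyl]-1-[2,3,4,5-tetramethoxy-6-(methoxymethoxy)phenyl]prop-2-en-1-one F1.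
- Weitz–Scheffer epoxidation (30% H2O2, NaOH, MeOH/THF, 0 °C) gives rac-trans-{3-[3-(benzyloxy)-2-methoxyphenyl]oxiran-2-yl}[2,3,4,5-tetramethoxy-6-(methoxymethoxy)phenyl]methanone F2.
- BF3·OEt2 in CH2Cl2 at −20 °C opens the epoxide at the benzylic carbon stabilised by the o-anisyl group. The aroyl group then migrates (House–Meinwald rearrangement) to give 2-[3-(benzyloxy)-2-methoxyphenyl]-3-oxo-3-[2,3,4,5-tetramethoxy-6-(methoxymethoxy)phenyl]propanal F3.
- HCl in MeOH at 50 °C removes the MOM group and cyclodehydrates the freed phenol onto the aldehyde. The fallback comes back to the route at 8.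

**Step 6 (one-pot double unmasking).**
- Risks: further demethylation at 6-OMe next to the boron-bound 5-oxygen, demethylation at 2'-OMe next to the boron-bound 3'-oxygen, and C-benzylation of ring B.
- The fallback separates the two cleavages into orthogonal reaction types. It sets out from 8.
- Hydrogenolysis (H2 1 atm, 10% Pd/C, EtOAc, rt, stopped at one equivalent of H2) gives 3-(3-hydroxy-2-methoxyphenyl)-5,6,7,8-tetramethoxy-4H-chromen-4-one F4.
- Brønsted-acid hydrolysis (3 M HCl in EtOH, reflux) then removes only the 5-O-methyl group, which is activated by the protonated peri carbonyl. This is the same selectivity that serves for 5-demethyl polymethoxyflavones. The fallback comes back to the route at 9.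

**Step 2 (Ullmann methoxylation of an o-bromophenol that carries an enolisable ketone).**
- Risks: hydrodebromination back to 1, slow turnover of the electron-rich phenoxide, and aldol self-condensation.
- The fallback installs the oxygen through C–H formylation and oxidation instead of C–Br substitution. It sets out from 1 and bypasses 2.
- Casnati–Skattebøl ortho-formylation (MgCl2, Et3N, paraformaldehyde, MeCN, reflux) at the only free position gives 3-acetyl-2-hydroxy-4,5,6-trimethoxybenzaldehyde F5.
- Dakin oxidation (H2O2, NaOH, 0 °C) gives 1-(2,3-dihydroxy-4,5,6-trimethoxyphenyl)ethan-1-one F6. The aldehyde reacts far faster than the hindered, chelated ketone.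
- MeI (1.0 equiv) with K2CO3 in acetone methylates only the free 3-OH, because the 2-OH is locked in the hydrogen bond to the acetyl group. The fallback comes back to the route at 3.

**Further compounds**
F1 | step 5 | (E)-3-[3-(benzyloxy)-2-methoxyphenyl]-1-[2,3,4,5-tetramethoxy-6-(methoxymethoxy)phenyl]prop-2-en-1-one | COCOc1c(OC)c(OC)c(OC)c(OC)c1C(=O)/C=C/c1cccc(OCc2ccccc2)c1OC
F2 | step 5 | rac-trans-{3-[3-(benzyloxy)-2-methoxyphenyl]oxiran-2-yl}[2,3,4,5-tetramethoxy-6-(methoxymethoxy)phenyl]methanone (one enantiomer of the racemate drawn) | COCOc1c(OC)c(OC)c(OC)c(OC)c1C(=O)[C@@H]1[C@H](O1)c1cccc(OCc2ccccc2)c1OC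
F3 | step 5 | 2-[3-(benzyloxy)-2-methoxyphenyl]-3-oxo-3-[2,3,4,5-tetramethoxy-6-(methoxymethoxy)phenyl]propanal (racemic, enolisable) | COCOc1c(OC)c(OC)c(OC)c(OC)c1C(=O)C(C=O)c1cccc(OCc2ccccc2)c1OC
F4 | step 6 | 3-(3-hydroxy-2-methoxyphenyl)-5,6,7,8-tetramethoxy-4H-chromen-4-one | COc1c(O)cccc1-c1coc2c(OC)c(OC)c(OC)c(OC)c2c1=O
F5 | step 2 | 3-acetyl-2-hydroxy-4,5,6-trimethoxybenzaldehyde | CC(=O)c1c(O)c(C=O)c(OC)c(OC)c1OC
F6 | step 2 | 1-(2,3-dihydroxy-4,5,6-trimethoxyphenyl)ethan-1-one | CC(=O)c1c(O)c(O)c(OC)c(OC)c1OC
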